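The vessel is closed, stirred and isothermal, and we follow it by A, the percentage of starting material left, rather than by the target made.

| flask | starting material | coupling partner | initiator | remark | time |
|---|---|---|---|---|---|
| midnight | 1.5 M | 1.4 M | 32 mM | run made earlier |  |
| noon | 1.5 M | 2 M | 32 mM | run made earlier |  |
| flask | 1.5 M | 2.70 M | 32 mM |  | 30 h |

| run | time / h | target / % | starting material / % |
|---|---|---|---|
| midnight | 4.00 | 23.5 | 76.2 |
| midnight | 8.00 | 40.5 | 59.2 |
| midnight | 10.0 | 48.5 | 52.7 |
| midnight | 15.0 | 61.5 | 39.1 |
| midnight | 20.0 | 70.5 | 28.8 |
| noon | 4.00 | 23.6 | 76.0 |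
| noon | 8.00 | 41.8 | 59.4 |
| noon | 10.0 | 47.5 | 52.1 |
| noon | 15.0 | 61.3 | 38.9 |
| noon | 20.0 | 71.3 | 28.9 |

(each reading ± 0.5 percentage points)

- the earlier runs were read with a standard deviation of 0.5 percentage points

- how much target the flask holds at 30 h, in percent of the starting material charged
- how much starting material the flask holds at 30 h, in percent of the starting material charged

The two runs differ in coupling partner, 1.4 M against 2 M, yet A reads 28.8% and 28.9% at 20.0 h. So we leave the partner out of the reckoning, although the flask's 2.70 M lies beyond both runs. At that time the midnight run's target and A add up to 99.3%, so we take the target as what A has lost.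

Taking the runs together, ln A falls by 0.0646 h⁻¹ over the first 10.0 h. But the fall slows: we define k, a pseudo-first-order constant, as the fall of ln A per hour from 10.0 h to 20.0 h, and read 0.0597 h⁻¹, which is less than the earlier figure. That stretch is the middle third of the flask's 30 h, and if the slowing stays steady, the middle k is also the mean k. So we commit to A = exp(−kt), which leaves 16.7% starting material and makes 83.3% target.

The forecast, holding that “the rate is essentially zero order in partner”, gives 83.5% target and 16.5% starting material.

The flask holds 83.4% target and 16.6% starting material at 30 h.

    starting material + initiating radical → capped initiator + first chain carrier (k = 9.07 × 10⁶ L mol⁻¹ h⁻¹)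
    coupling partner + first chain carrier ⇌ target + second chain carrier (K = 4.50, k = 3.48 × 10⁵ L mol⁻¹ h⁻¹)
    2 second chain carrier → ended chains (k = 4.00 × 10⁶ L mol⁻¹ s⁻¹)
    starting material + second chain carrier → by-product + first chain carrier (k = 3.38 × 10⁵ L mol⁻¹ h⁻¹)
    initiator → 2 initiating radical (k = 0.0173 h⁻¹)

Over its 30 h this flask has a mean k of 0.0599 h⁻¹, and at the end starting material goes 19 times faster by its step with second chain carrier than by its step with initiating radical. A neighbouring flask charged with 0.0080 M of initiator, a quarter of this flask's charge, holds 41.4% starting material at the same time, which is a mean k of 0.0294 h⁻¹, half of this flask's 0.0599 h⁻¹.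

(The readings are simulated for an exercise, noise included.)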